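The cyclopentane of the target (C2 carrying the C1 carbinol CMe2OH, C3 and C4 methylenes, C5 the methyl carbinol, C6 carrying the polyene carbon C7) is cut into an alkyne C7–C6≡C2–C1, a two-carbon alkene unit C3–C4 and carbon monoxide as C5. Everything rests on a Pauson–Khand [2+2+1] cyclization in which the alkene is a vinylsilane held on the C1 oxygen. It forms C2–C3, C4–C5 and C5–C6 at once, forces the C7-bearing carbon next to the carbonyl, and sheds silicon afterwards. The precursor is the vinyl(dimethyl)silyl ether of the tertiary propargylic alcohol TBSOCH2–C≡C–CMe2OH. Methyl addition, hydroxyl-directed hydrogenation and a C30 Wittig coupling finish the synthesis.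

Key step: step 3

Locants: C1–C8 are the carotenoid positions of the end group (C1 = carbinol carbon of CMe2OH, C2 = ring CH bearing it, C3/C4 = ring CH2, C5 = ring C(CH3)OH, C6 = ring CH bearing the chain, C7/C8 = first two chain carbons). TBS = tert-butyldimethylsilyl, TES = triethylsilyl.

Target configuration: in the given structure the ring hydrogens at C2 and C6 and the C5 hydroxyl lie on one face, and C1, C7 and the C5 methyl on the other; the descriptors are 2R,5R,6R.

Assumption: in step 5 the catalyst is taken to tell the carbonyl faces apart as it does for 2-substituted cycloalkenones; the ligand L* (trans-N,N′-bis[(2-exo-hydroxy-7,7-dimethylbicyclo[2.2.1]heptan-1-yl)methylsulfonyl]cyclohexane-1,2-diamine, either antipode accessible) is the enantiomer that sends methyl to the Si face.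

Assumption: phosphonate 24 is taken as a purchasable reagent (it is the Arbuzov product of ethyl (2E)-4-bromo-2-methylbut-2-enoate and P(OEt)3).

**Route**

Step 1
Reactants: 1 tert-butyl(dimethyl)(prop-2-yn-1-yloxy)silane; 2 acetone
Product: 4 5-{[tert-butyl(dimethyl)silyl]oxy}-2-methylpent-3-yn-2-ol, via lithium acetylide 3 (not isolated)
Conditions: n-BuLi, THF, −78 °C; then 2, −78 → 0 °C; H2O
Reagents that add atoms: none
Why: Deprotonation of the terminal alkyne and 1,2-addition of the acetylide to the ketone (acetylide addition) should give the tertiary propargylic alcohol with the whole C7–C6≡C2–C1 unit in one operation and without touching the silyl ether.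

Step 2
Reactants: 4 5-{[tert-butyl(dimethyl)silyl]oxy}-2-methylpent-3-yn-2-ol; 5 chloro(ethenyl)dimethylsilane
Product: 6 {[5-{[tert-butyl(dimethyl)silyl]oxy}-2-methylpent-3-yn-2-yl]oxy}(ethenyl)dimethylsilane
Conditions: imidazole, DMF, 0 °C → rt
Reagents that add atoms: none
Why: Imidazole-promoted silylation of the tertiary hydroxyl by the small chlorosilane (silyl ether formation) should place the vinyl group three atoms from the alkyne, the spacing of a 1,6-enyne.

Step 3
Reactants: 6 {[5-{[tert-butyl(dimethyl)silyl]oxy}-2-methylpent-3-yn-2-yl]oxy}(ethenyl)dimethylsilane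
Product: 10 2-({[tert-butyl(dimethyl)silyl]oxy}methyl)-3-(2-hydroxypropan-2-yl)cyclopent-2-en-1-one, via hexacarbonyldicobalt alkyne complex 7 (not isolated), via silicon-bridged bicyclic enone 8 (not isolated), via silanol ether 9 (not isolated)
Conditions: Co2(CO)8 (1.1 equiv), CH2Cl2, rt; then MeCN/H2O (99:1), 80 °C; SiO2
Reagents that add atoms: Co2(CO)8 (donor of the C5 carbonyl as CO), O=C=[Co](=C=O)(=C=O)(=C=O)[Co](=C=O)(=C=O)(=C=O)=C=O
Why: Co2(CO)8 should form the Co2(CO)6 complex 7 of the alkyne, loss of CO on heating lets the tethered vinyl group coordinate and insert into the Co–C2 bond, CO inserts on the C4 side and reductive elimination joins C5 to C6. The closest known reaction type is the intramolecular Pauson–Khand reaction of vinylsilyl ethers of propargylic alcohols in wet acetonitrile, where the silicon bridge is lost in the same operation. The cyclopentenone is closed as the [2+2+1] ring (C2–C3, C4–C5, C5–C6), the C2–C3 bond forming in an exo sense that creates the transient five-membered 1,2-oxasilolane of 8; water then attacks silicon of this γ-silyl enone (a vinylogous α-silyl ketone), the dienol is protonated at C3 to give silanol 9, and the remaining Si–O bond is hydrolysed. No stereocentre is set: the C3 centre of 8 disappears when silicon leaves. The selectivity needed is regiochemical, C6 with its CH2O group next to the carbonyl and C2 with the carbinol carbon beta to it, and the three-atom C1–O–Si tether secures it because only the silicon-bearing vinyl carbon can reach C2, whereas free ethylene would place the bulkier CMe2O group next to the carbonyl. The gem-dimethyl group at C1 should favour the folded conformer, and the alkyne is complexed in dry CH2Cl2 before water is admitted so that the tertiary silyl ether is not hydrolysed first.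

Step 4
Reactants: 10 2-({[tert-butyl(dimethyl)silyl]oxy}methyl)-3-(2-hydroxypropan-2-yl)cyclopent-2-en-1-one
Product: 11 2-({[tert-butyl(dimethyl)silyl]oxy}methyl)-3-[2-(triethylsilyloxy)propan-2-yl]cyclopent-2-en-1-one
Conditions: Et3SiOTf, 2,6-lutidine, CH2Cl2, −78 °C
Reagents that add atoms: triethylsilyl trifluoromethanesulfonate, CC[Si](CC)(CC)OS(=O)(=O)C(F)(F)F
Why: Silylation of the tertiary alcohol with a silyl triflate and a hindered pyridine (silyl ether formation) should cap the C1 hydroxyl so that it neither consumes the zinc reagent in step 5 nor competes as a face-blind directing group in step 6, the low temperature keeping the ketone from enol silylation.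

Step 5
Reactants: 11 2-({[tert-butyl(dimethyl)silyl]oxy}methyl)-3-[2-(triethylsilyloxy)propan-2-yl]cyclopent-2-en-1-one
Product: 12 (1R)-2-({[tert-butyl(dimethyl)silyl]oxy}methyl)-1-methyl-3-[2-(triethylsilyloxy)propan-2-yl]cyclopent-2-en-1-ol
Conditions: Me2Zn (3 equiv), Ti(OiPr)4 (1.2 equiv), L* (10 mol%), toluene/hexane, rt
Reagents that add atoms: dimethylzinc, C[Zn]C
Why: Catalytic enantioselective 1,2-addition of a dialkylzinc to a ketone under Ti(OiPr)4 and the chiral bis(sulfonamide) diol L*, a reaction type established for α-substituted cyclic enones, should deliver methyl to the Si face of the C5 carbonyl because the catalyst tells the substituted sp2 carbon C6 from the C4 methylene, which sets (R)-C5.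

Step 6
Reactants: 12 (1R)-2-({[tert-butyl(dimethyl)silyl]oxy}methyl)-1-methyl-3-[2-(triethylsilyloxy)propan-2-yl]cyclopent-2-en-1-ol
Product: 13 (1R,2S,3R)-2-({[tert-butyl(dimethyl)silyl]oxy}methyl)-1-methyl-3-[2-(triethylsilyloxy)propan-2-yl]cyclopentan-1-ol
Conditions: [Ir(cod)(PCy3)(py)]PF6 (10 mol%), H2 (1–10 bar), CH2Cl2, rt
Reagents that add atoms: none
Why: Hydroxyl-directed homogeneous hydrogenation: the cationic iridium centre binds the only free hydroxyl (at C5) and adds H2 to the tetrasubstituted C2=C6 alkene from that face, so both new hydrogens end up syn to the hydroxyl (C2 R, C6 S) while the two silyl ethers do not coordinate.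

Step 7
Reactants: 13 (1R,2S,3R)-2-({[tert-butyl(dimethyl)silyl]oxy}methyl)-1-methyl-3-[2-(triethylsilyloxy)propan-2-yl]cyclopentan-1-ol
Product: 14 (1R,2S,3R)-2-(hydroxymethyl)-3-(2-hydroxypropan-2-yl)-1-methylcyclopentan-1-ol
Conditions: Bu4NF (3 equiv), THF, rt → 40 °C
Reagents that add atoms: none
Why: Fluoride-mediated cleavage of both silyl ethers (desilylation) under non-ionizing conditions should free the primary and the tertiary hydroxyl without risk to the two tertiary carbinols.

Step 8
Reactants: 14 (1R,2S,3R)-2-(hydroxymethyl)-3-(2-hydroxypropan-2-yl)-1-methylcyclopentan-1-ol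
Product: 16 (3aR,6R,6aR)-3,3,6-trimethylhexahydro-1H-cyclopenta[c]furan-1,6-diol (lactol; both C1 epimers), via hydroxy aldehyde 15 (not isolated)
Conditions: IBX (1.3 equiv), DMSO, rt
Reagents that add atoms: none
Why: IBX oxidation of a 1,4-diol stops at the lactol: the primary alcohol is oxidized to aldehyde 15, which the cis C1 hydroxyl traps as the cis-fused five-membered hemiacetal, and this masks the β-hydroxy aldehyde against epimerization at C6 and dehydration while the tertiary alcohols stay inert.

Step 9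
Reactants: 17 pseudoionone, (3E,5E)-6,10-dimethylundeca-3,5,9-trien-2-one
Product: 18 (4E,6E)-3,7,11-trimethyldodeca-1,4,6,10-tetraen-3-ol (racemic)
Conditions: CH2=CHMgBr, THF, 0 °C; H2O
Reagents that add atoms: vinylmagnesium bromide, C=C[Mg]Br
Why: Grignard 1,2-addition to the dienone carbonyl should give the tertiary vinyl carbinol, whose racemic centre is lost in the next step.

Step 10
Reactants: 18 (4E,6E)-3,7,11-trimethyldodeca-1,4,6,10-tetraen-3-ol
Product: 19 [(2E,4E,6E)-3,7,11-trimethyldodeca-2,4,6,10-tetraen-1-yl]triphenylphosphonium bromide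
Conditions: Ph3P·HBr, MeOH, rt; crystallization
Reagents that add atoms: triphenylphosphine hydrobromide, [Br-].[PH+](c1ccccc1)(c1ccccc1)c1ccccc1
Why: Acid-promoted ionization of the tertiary vinyl carbinol and capture of the allylic cation by triphenylphosphine at the primary terminus (phosphonium salt formation with allylic transposition) should give the conjugated salt, the 2E isomer being secured by crystallization.

Step 11
Reactants: 19 [(2E,4E,6E)-3,7,11-trimethyldodeca-2,4,6,10-tetraen-1-yl]triphenylphosphonium bromide; 20 (2E,4E,6E)-2,7-dimethylocta-2,4,6-trienedial (3 equiv)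
Product: 23 (2E,4E,6E,8E,10E,12E,14E)-2,7,11,15,19-pentamethylicosa-2,4,6,8,10,12,14,18-octaenal, via C15 ylide 21 (not isolated), via 8Z aldehyde 22 (not isolated)
Conditions: NaOMe, CH2Cl2/MeOH, 0 °C → rt, dark; then I2 (cat.), CH2Cl2, rt
Reagents that add atoms: none
Why: Wittig olefination of one formyl group of the symmetrical dialdehyde, kept in excess to suppress double olefination, followed by iodine-catalysed Z-to-E equilibration of the new disubstituted double bond should give the all-E C25 aldehyde.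

Step 12
Reactants: 23 (2E,4E,6E,8E,10E,12E,14E)-2,7,11,15,19-pentamethylicosa-2,4,6,8,10,12,14,18-octaenal; 24 ethyl (2E)-4-(diethoxyphosphoryl)-2-methylbut-2-enoate
Product: 26 ethyl (2E,4E,6E,8E,10E,12E,14E,16E,18E)-2,6,11,15,19,23-hexamethyltetracosa-2,4,6,8,10,12,14,16,18,22-decaenoate, via sodium phosphonate carbanion 25 (not isolated)
Conditions: NaH, THF, 0 °C → rt, dark
Reagents that add atoms: none
Why: Horner–Wadsworth–Emmons olefination with the stabilized allylic phosphonate anion, which reacts at the phosphorus-bearing carbon, should form the new disubstituted double bond E-selectively and add the last five carbons as the conjugated ester.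

Step 13
Reactants: 26 ethyl (2E,4E,6E,8E,10E,12E,14E,16E,18E)-2,6,11,15,19,23-hexamethyltetracosa-2,4,6,8,10,12,14,16,18,22-decaenoate
Product: 27 (2E,4E,6E,8E,10E,12E,14E,16E,18E)-2,6,11,15,19,23-hexamethyltetracosa-2,4,6,8,10,12,14,16,18,22-decaen-1-ol
Conditions: iBu2AlH, CH2Cl2, −78 °C; aq. potassium sodium tartrate
Reagents that add atoms: none
Why: Hydride 1,2-reduction of the conjugated ester at low temperature should give the primary allylic alcohol and leave the polyene untouched.

Step 14
Reactants: 27 (2E,4E,6E,8E,10E,12E,14E,16E,18E)-2,6,11,15,19,23-hexamethyltetracosa-2,4,6,8,10,12,14,16,18,22-decaen-1-ol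
Product: 28 [(2E,4E,6E,8E,10E,12E,14E,16E,18E)-2,6,11,15,19,23-hexamethyltetracosa-2,4,6,8,10,12,14,16,18,22-decaen-1-yl]triphenylphosphonium bromide
Conditions: Ph3P·HBr, MeOH/CH2Cl2, 0 °C → rt, dark
Reagents that add atoms: triphenylphosphine hydrobromide, [Br-].[PH+](c1ccccc1)(c1ccccc1)c1ccccc1
Why: Phosphonium salt formation from a polyenyl allylic alcohol through its delocalized cation should put phosphorus on the unsubstituted terminus C8, the position that keeps the full conjugation.

Step 15
Reactants: 16 (3aR,6R,6aR)-3,3,6-trimethylhexahydro-1H-cyclopenta[c]furan-1,6-diol; 28 [(2E,4E,6E,8E,10E,12E,14E,16E,18E)-2,6,11,15,19,23-hexamethyltetracosa-2,4,6,8,10,12,14,16,18,22-decaen-1-yl]triphenylphosphonium bromide (2 equiv)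
Product: 31 (2R,5R,6R)-2,6-cyclolycopene-1,5-diol (target), via C30 ylide 29 (not isolated), via 7Z isomer 30 (not isolated)
Conditions: NaOMe, CH2Cl2/MeOH, 0 °C → rt, dark; then EtOH, reflux, N2; crystallization
Reagents that add atoms: none
Why: Wittig olefination of a lactol: 16 stands in ring–chain equilibrium with its open form, the hydroxy aldehyde 15 already met in step 8, and ylide 29 takes this tautomer as the hemiacetal releases it, forming C7=C8 without touching C2, C5 or C6 because free aldehyde is never present in more than trace amount, after which the hindered 7Z isomer is equilibrated thermally to the all-E polyene.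

**Compound list**

1 | tert-butyl(dimethyl)(prop-2-yn-1-yloxy)silane | C#CCO[Si](C)(C)C(C)(C)C | starting material
2 | acetone | CC(C)=O | starting material
3 | lithium acetylide of 1 | [Li]C#CCO[Si](C)(C)C(C)(C)C | intermediate
4 | 5-{[tert-butyl(dimethyl)silyl]oxy}-2-methylpent-3-yn-2-ol | CC(C)(O)C#CCO[Si](C)(C)C(C)(C)C | intermediate
5 | chloro(ethenyl)dimethylsilane | C=C[Si](C)(C)Cl | starting material
6 | {[5-{[tert-butyl(dimethyl)silyl]oxy}-2-methylpent-3-yn-2-yl]oxy}(ethenyl)dimethylsilane | C=C[Si](C)(C)OC(C)(C)C#CCO[Si](C)(C)C(C)(C)C | intermediate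
7 | Co2(CO)6 complex of the alkyne of 6 (C2Co2 tetrahedrane core) | C=C[Si](C)(C)OC(C)(C)C12C3(CO[Si](C)(C)C(C)(C)C)[Co]1(=C=O)(=C=O)(=C=O)[Co]23(=C=O)(=C=O)=C=O | intermediate
8 | 4-({[tert-butyl(dimethyl)silyl]oxy}methyl)-1,1,3,3-tetramethyl-1,3,6,6a-tetrahydro-5H-cyclopenta[c][1,2]oxasilol-5-one (racemic) | CC1(C)O[Si](C)(C)C2CC(=O)C(CO[Si](C)(C)C(C)(C)C)=C12 | intermediate
9 | 2-({[tert-butyl(dimethyl)silyl]oxy}methyl)-3-(2-{[hydroxy(dimethyl)silyl]oxy}propan-2-yl)cyclopent-2-en-1-one | CC(C)(O[Si](C)(C)O)C1=C(CO[Si](C)(C)C(C)(C)C)C(=O)CC1 | intermediate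
10 | 2-({[tert-butyl(dimethyl)silyl]oxy}methyl)-3-(2-hydroxypropan-2-yl)cyclopent-2-en-1-one | CC(C)(O)C1=C(CO[Si](C)(C)C(C)(C)C)C(=O)CC1 | intermediate
11 | 2-({[tert-butyl(dimethyl)silyl]oxy}methyl)-3-[2-(triethylsilyloxy)propan-2-yl]cyclopent-2-en-1-one | CC[Si](CC)(CC)OC(C)(C)C1=C(CO[Si](C)(C)C(C)(C)C)C(=O)CC1 | intermediate
12 | (1R)-2-({[tert-butyl(dimethyl)silyl]oxy}methyl)-1-methyl-3-[2-(triethylsilyloxy)propan-2-yl]cyclopent-2-en-1-ol | CC(C)(C)[Si](C)(C)OCC1=C(C(C)(C)O[Si](CC)(CC)CC)CC[C@@]1(C)O | intermediate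
13 | (1R,2S,3R)-2-({[tert-butyl(dimethyl)silyl]oxy}methyl)-1-methyl-3-[2-(triethylsilyloxy)propan-2-yl]cyclopentan-1-ol | CC(C)(C)[Si](C)(C)OC[C@@H]1[C@H](C(C)(C)O[Si](CC)(CC)CC)CC[C@@]1(C)O | intermediate
14 | (1R,2S,3R)-2-(hydroxymethyl)-3-(2-hydroxypropan-2-yl)-1-methylcyclopentan-1-ol | OC[C@@H]1[C@H](C(C)(C)O)CC[C@@]1(C)O | intermediate
15 | (1R,2R,5R)-2-hydroxy-5-(2-hydroxypropan-2-yl)-2-methylcyclopentane-1-carbaldehyde | O=C[C@@H]1[C@H](C(C)(C)O)CC[C@@]1(C)O | intermediate
16 | (3aR,6R,6aR)-3,3,6-trimethylhexahydro-1H-cyclopenta[c]furan-1,6-diol (both C1 epimers) | OC1OC(C)(C)[C@@H]2CC[C@@](C)(O)[C@H]12 | intermediate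
17 | pseudoionone, (3E,5E)-6,10-dimethylundeca-3,5,9-trien-2-one | CC(C)=CCC/C(C)=C/C=C/C(C)=O | starting material
18 | (4E,6E)-3,7,11-trimethyldodeca-1,4,6,10-tetraen-3-ol (racemic) | CC(C)=CCC/C(C)=C/C=C/C(C)(O)C=C | intermediate
19 | [(2E,4E,6E)-3,7,11-trimethyldodeca-2,4,6,10-tetraen-1-yl]triphenylphosphonium bromide | CC(C)=CCC/C(C)=C/C=C/C(C)=C/C[P+](c1ccccc1)(c1ccccc1)c1ccccc1.[Br-] | intermediate
20 | (2E,4E,6E)-2,7-dimethylocta-2,4,6-trienedial | O=C/C(C)=C/C=C/C=C(C)/C=O | starting material
21 | C15 ylide from 19 | CC(C)=CCC/C(C)=C/C=C/C(C)=C/C=P(c1ccccc1)(c1ccccc1)c1ccccc1 | intermediate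
22 | (2E,4E,6E,8Z,10E,12E,14E)-2,7,11,15,19-pentamethylicosa-2,4,6,8,10,12,14,18-octaenal | CC(C)=CCC\C(C)=C\C=C\C(C)=C\C=C/C(C)=C/C=C/C=C(C)/C=O | intermediate
23 | (2E,4E,6E,8E,10E,12E,14E)-2,7,11,15,19-pentamethylicosa-2,4,6,8,10,12,14,18-octaenal | CC(C)=CCC/C(C)=C/C=C/C(C)=C/C=C/C(C)=C/C=C/C=C(C)/C=O | intermediate
24 | ethyl (2E)-4-(diethoxyphosphoryl)-2-methylbut-2-enoate | CCOC(=O)/C(C)=C/CP(=O)(OCC)OCC | starting material
25 | sodium salt of the carbanion of 24 | CCOC(=O)/C(C)=C/[CH-]P(=O)(OCC)OCC.[Na+] | intermediate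
26 | ethyl (2E,4E,6E,8E,10E,12E,14E,16E,18E)-2,6,11,15,19,23-hexamethyltetracosa-2,4,6,8,10,12,14,16,18,22-decaenoate | CC(C)=CCC/C(C)=C/C=C/C(C)=C/C=C/C(C)=C/C=C/C=C(C)/C=C/C=C(C)/C(=O)OCC | intermediate
27 | (2E,4E,6E,8E,10E,12E,14E,16E,18E)-2,6,11,15,19,23-hexamethyltetracosa-2,4,6,8,10,12,14,16,18,22-decaen-1-ol | CC(C)=CCC/C(C)=C/C=C/C(C)=C/C=C/C(C)=C/C=C/C=C(C)/C=C/C=C(C)/CO | intermediate
28 | [(2E,4E,6E,8E,10E,12E,14E,16E,18E)-2,6,11,15,19,23-hexamethyltetracosa-2,4,6,8,10,12,14,16,18,22-decaen-1-yl]triphenylphosphonium bromide | CC(C)=CCC/C(C)=C/C=C/C(C)=C/C=C/C(C)=C/C=C/C=C(C)/C=C/C=C(C)/C[P+](c1ccccc1)(c1ccccc1)c1ccccc1.[Br-] | intermediate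
29 | C30 ylide from 28 | CC(C)=CCC/C(C)=C/C=C/C(C)=C/C=C/C(C)=C/C=C/C=C(C)/C=C/C=C(C)/C=P(c1ccccc1)(c1ccccc1)c1ccccc1 | intermediate
30 | (7Z)-isomer of 31 | CC(C)=CCC/C(C)=C/C=C/C(C)=C/C=C/C(C)=C/C=C/C=C(C)/C=C/C=C(C)/C=C\[C@@H]1[C@H](C(C)(C)O)CC[C@@]1(C)O | intermediate
31 | (2R,5R,6R)-2,6-cyclolycopene-1,5-diol; (1R,2R,3R)-3-(2-hydroxypropan-2-yl)-1-methyl-2-[(1E,3E,5E,7E,9E,11E,13E,15E,17E,19E)-3,7,12,16,20,24-hexamethylpentacosa-1,3,5,7,9,11,13,15,17,19,23-undecaen-1-yl]cyclopentan-1-ol | CC(C)=CCC/C(C)=C/C=C/C(C)=C/C=C/C(C)=C/C=C/C=C(C)/C=C/C=C(C)/C=C/[C@@H]1[C@H](C(C)(C)O)CC[C@@]1(C)O | target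

**Step count and risk**

Total steps: 15. Longest linear sequence: 9 (steps 1–8 and 15); the C30 branch is steps 9–14.

Most likely to fail, in order:

Step 3. The tethered vinyl group may fail to insert at a cobalt-complexed alkyne that carries a quaternary propargylic carbon. The tertiary silyl ether may also hydrolyse in the wet medium before ring closure, or the C1 oxygen may be lost reductively from the complexed propargylic position. The fallback sets out from acetone 2 and comes back at enone 11; it is a copper-mediated [3+2] annulation of a zinc homoenolate with an acetylenic ester, in which conjugate addition fixes the same regiochemistry. Acetone 2 is added to lithiated methyl propiolate (LiN(iPr)2, THF, −78 °C) to give methyl 4-hydroxy-4-methylpent-2-ynoate F1, which is silylated (Et3SiOTf, 2,6-lutidine) to methyl 4-methyl-4-(triethylsilyloxy)pent-2-ynoate F2. Zn(CH2CH2CO2Et)2 (from [(1-ethoxycyclopropyl)oxy]trimethylsilane and ZnCl2) with CuBr·SMe2 and HMPA in THF should add its three-carbon chain to C2. The vinyl metal so formed should then close on the ethyl ester to give methyl 5-oxo-2-[2-(triethylsilyloxy)propan-2-yl]cyclopent-1-ene-1-carboxylate F3. iBu2AlH reduces ketone and ester to racemic 2-(hydroxymethyl)-3-[2-(triethylsilyloxy)propan-2-yl]cyclopent-2-en-1-ol F4. t-BuMe2SiCl/imidazole silylates the primary hydroxyl to give racemic 2-({[tert-butyl(dimethyl)silyl]oxy}methyl)-3-[2-(triethylsilyloxy)propan-2-yl]cyclopent-2-en-1-ol F5, and MnO2 oxidizes the ring allylic alcohol to 11.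

Step 6. Hydrogen uptake may not occur at an alkene flanked by two quaternary carbons. The acidic iridium hydride may also ionize and dehydrate the tertiary allylic alcohol, or hydrogen may be delivered to the wrong face. The fallback sets out from 12 and comes back at lactol 16; it relays the C5 configuration through a flat bicyclic butenolide whose ring fusion can only become cis. Bu4NF removes both silyl groups from 12 to give (1R)-2-(hydroxymethyl)-3-(2-hydroxypropan-2-yl)-1-methylcyclopent-2-en-1-ol F6. MnO2 oxidizes the allylic primary alcohol and then the lactol it forms with the C1 hydroxyl to (6R)-6-hydroxy-3,3,6-trimethyl-3,4,5,6-tetrahydro-1H-cyclopenta[c]furan-1-one F7. Heterogeneous hydrogenation (H2, Rh/Al2O3, EtOAc) should take place on the face of the small, surface-binding C5 hydroxyl and away from the C5 methyl, giving (3aR,6R,6aR)-6-hydroxy-3,3,6-trimethylhexahydro-1H-cyclopenta[c]furan-1-one F8. iBu2AlH at −78 °C then reduces the lactone to 16.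

Step 5. Addition to the hindered ketone may be slow and lose out to enolization by the zinc reagent, or the catalyst may discriminate the carbonyl faces poorly. The fallback sets out from 11 and comes back at 12; it replaces asymmetric catalysis by racemic addition and resolution. MeLi with anhydrous CeCl3 (THF, −78 °C) should add to the ketone without enolization to give racemic 2-({[tert-butyl(dimethyl)silyl]oxy}methyl)-1-methyl-3-[2-(triethylsilyloxy)propan-2-yl]cyclopent-2-en-1-ol F9. The enantiomers are then separated by preparative chromatography on a chiral stationary phase (cellulose tris(3,5-dimethylphenylcarbamate)), the (R) enantiomer being 12.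

Further compounds
F1 | step 3 | methyl 4-hydroxy-4-methylpent-2-ynoate | COC(=O)C#CC(C)(C)O
F2 | step 3 | methyl 4-methyl-4-(triethylsilyloxy)pent-2-ynoate | COC(=O)C#CC(C)(C)O[Si](CC)(CC)CC
F3 | step 3 | methyl 5-oxo-2-[2-(triethylsilyloxy)propan-2-yl]cyclopent-1-ene-1-carboxylate | COC(=O)C1=C(C(C)(C)O[Si](CC)(CC)CC)CCC1=O
F4 | step 3 | 2-(hydroxymethyl)-3-[2-(triethylsilyloxy)propan-2-yl]cyclopent-2-en-1-ol (racemic) | OCC1=C(C(C)(C)O[Si](CC)(CC)CC)CCC1O
F5 | step 3 | 2-({[tert-butyl(dimethyl)silyl]oxy}methyl)-3-[2-(triethylsilyloxy)propan-2-yl]cyclopent-2-en-1-ol (racemic) | CC(C)(C)[Si](C)(C)OCC1=C(C(C)(C)O[Si](CC)(CC)CC)CCC1O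
F6 | step 6 | (1R)-2-(hydroxymethyl)-3-(2-hydroxypropan-2-yl)-1-methylcyclopent-2-en-1-ol | OCC1=C(C(C)(C)O)CC[C@@]1(C)O
F7 | step 6 | (6R)-6-hydroxy-3,3,6-trimethyl-3,4,5,6-tetrahydro-1H-cyclopenta[c]furan-1-one | CC1(C)OC(=O)C2=C1CC[C@@]2(C)O
F8 | step 6 | (3aR,6R,6aR)-6-hydroxy-3,3,6-trimethylhexahydro-1H-cyclopenta[c]furan-1-one | O=C1OC(C)(C)[C@@H]2CC[C@@](C)(O)[C@H]12
F9 | step 5 | 2-({[tert-butyl(dimethyl)silyl]oxy}methyl)-1-methyl-3-[2-(triethylsilyloxy)propan-2-yl]cyclopent-2-en-1-ol (racemic) | CC(C)(C)[Si](C)(C)OCC1=C(C(C)(C)O[Si](CC)(CC)CC)CCC1(C)O
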